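Readings and results were computed for substances that don't exist; scatter was added.

Charges first: [starting material] stands at 0.050 M in oak and cedar as in the two runs, while [coupling partner] differs from flask to flask.

the same everywhere: starting material 0.050 M
- autumn: coupling partner 0.21 M; run made earlier
- summer: coupling partner 0.33 M; run made earlier
- oak: coupling partner 0.250 M; time 4.0 min
- cedar: coupling partner 0.380 M; time 4.0 min

| run | time / s | starting material / % | target / % |
|---|---|---|---|
| autumn | 20.0 | 100.1 | 0 |
| autumn | 40.0 | 100.4 | 0 |
| autumn | 60.0 | 98.0 | 1.9 |
| autumn | 80.0 | 98.1 | 1.3 |
| autumn | 90.0 | 97.4 | 2.4 |
| autumn | 120 | 94.7 | 4.1 |
| summer | 10.0 | 100.2 | 0.5 |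
| summer | 15.0 | 99.6 | 0 |
| summer | 25.0 | 99.2 | 1.5 |
| summer | 40.0 | 98.1 | 1.7 |
| summer | 80.0 | 93.2 | 5.8 |
| summer | 120 | 82.7 | 17.9 |

(readings scatter by 0.5 percentage points)

- steps under discussion: starting material + coupling partner -> target + released group; coupling partner <-> dormant form; starting material + coupling partner + released group -> target + 2 released group

- which of these there is most of at the end, counted by the starting material in it, oak (starting material / target)
- which of these there is most of at the end, counted by the starting material in it, cedar (starting material / target)
- final amount of the leader among these, as a percentage of the starting material charged, in oak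
- final amount of the leader among these, as a percentage of the starting material charged, in cedar

The readings show target creeping, then climbing: a direct route seeds released group, and released group feeds its own formation (autocatalysis). Growth of that kind lifts the odds, target over starting material, exponentially from a small seed. At 120 s the odds read 0.216 in summer and 0.0433 in autumn, so

κ = ln(summer odds / autumn odds) / (difference in [coupling partner] × [starting material] × time) = 2.24 M⁻² s⁻¹

This κ is the feedback constant, read off scattered readings: the rise in ln(odds) per unit of [starting material] × [coupling partner] × time. Run back from summer, it leaves a seed of 1.30 × 10⁻⁴ M of released group, so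

ln(odds) = ln(seed / [starting material]) + stretch × κ × [starting material] × [coupling partner] × 120 s

The stretch counts the time the feedback works, in units of that reading, and oak and cedar run twice as long as that reading. Two extreme flasks can be solved at once. If feedback stops at 120 s, the stretch is 1, and target ends at 6.89% in oak and 29.7% in cedar. If feedback runs on at its pace up to 120 s, the stretch is 2, giving 67.9% and 98.6%. Coupling partner can pass into the dormant form, and the runs carry no reading of either, so this reckoning takes the middle, a stretch of 1.50:

oak: target 28.4%
cedar: target 84.4%

The forecast names starting material for oak at 63% and target for cedar at 86%, adding “Oak sits on the steep part of the curve, so it is uncertain.” It stands close to this reckoning on cedar and differs on oak.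

The flasks give starting material leading oak at 73.7% and target leading cedar at 76.3%.

    starting material + coupling partner → target + released group (k = 5.32 × 10⁻⁴ M⁻¹ s⁻¹)
    coupling partner ⇌ dormant form (K = 5.20, k = 0.00723 s⁻¹)
    starting material + coupling partner + released group → target + 2 released group (k = 3.07 M⁻² s⁻¹)

Read back through κ, the end odds give a stretch of 1.47 in oak and 1.40 in cedar, both inside the two extremes. A neighbour of cedar is charged with 0.020 M of starting material. The reckoning keeps the same seed concentration and shrinks the exponent with the charge, so the stretch of 1.50 puts target at 12.1%. That flask ends with starting material leading at 87.1% and target at 12.9%.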